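**Strategy**

1. Numbering follows the open C20 chain (C1=C2 vinyl, C3 carbinol, C14 bromide, C15 chloride). Working backwards, the C3 silyl group comes off, the chloride and bromide go back through a (14R)-14,15-oxirane to a C14=C15 alkene, and then the C6–C11 and C7–O bonds are cut together.
2. That double cut is possible because the core is a cyclohexane C6–C7–C8–C9–C10–C11 whose ether oxygen spans C7 and C10 (a 7-oxabicyclo[2.2.1]heptane). This is the pattern left when a C6=C7 alkene attacks C11 of a 10,11-oxirane and the oxygen that stays on C10 traps the C7 cation.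
3. The resulting (6Z)-cis-10,11-epoxide is traced to a C10 ketone and cut at C8–C9 into a C1–C8 Z-allylic bromide and a C9–C16 methyl ketone, each made from (S)-linalool.
4. Forward: the chain is joined by enolate alkylation, the oxirane is installed, the carbocycle and the oxygen bridge close in one operation, and the halogens are placed last through a transient 14,15-oxirane.
5. Stereochemistry: C3 and C11 come from linalool (C11 is inverted in the bicyclization); C10 from a CBS reduction followed by inversion on oxirane closure; C6 and C7 from the bicyclization; C14 from a Shi epoxidation followed by SN2 bromide opening.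

Key step: step 12

Assumption: (S)-(+)-linalool is bought in high enantiomeric purity (both stereogenic fragments derive from it), and the chain numbering C1–C16 defined above is kept for all intermediates.

**Route**

Step 1
Reactants: 1 (S)-(+)-linalool
Product: 2 (3S)-3-(tert-butyldimethylsilyloxy)-3,7-dimethylocta-1,6-diene
Conditions: TBSOTf, 2,6-lutidine, CH2Cl2, 0 °C → rt
Reagents that add atoms: tert-butyldimethylsilyl trifluoromethanesulfonate CC(C)(C)[Si](C)(C)OS(=O)(=O)C(F)(F)F
Why: Silyl ether formation with a silyl triflate and a hindered pyridine base is the standard way to cap a tertiary alcohol, and the C3 stereocentre is not involved.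

Step 2
Reactants: 2 linalool tert-butyldimethylsilyl ether
Product: 4 (4S)-4-(tert-butyldimethylsilyloxy)-4-methylhex-5-enal, via ozonide 3 (not isolated)
Conditions: O3, CH2Cl2, −78 °C, Sudan Red 7B end point; then PPh3, −78 °C → rt
Reagents that add atoms: ozone [O-][O+]=O
Why: Ozonolysis is chemoselective for the electron-rich trisubstituted alkene over the vinyl group beside the quaternary silyloxy carbon, the dye marking the point at which that alkene is consumed, and PPh3 reduces the ozonide to the aldehyde with loss of acetone.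

Step 3
Reactants: 4 C6 aldehyde; 5 ethyl 2-[bis(2,2,2-trifluoroethoxy)phosphoryl]propanoate (racemic)
Product: 7 ethyl (2Z,6S)-6-(tert-butyldimethylsilyloxy)-2,6-dimethylocta-2,7-dienoate, via potassium phosphonate carbanion 6 (not isolated)
Conditions: KN(SiMe3)2, 18-crown-6, THF, −78 °C
Reagents that add atoms: none
Why: Still–Gennari olefination (the Z-selective Horner–Wadsworth–Emmons variant): the electron-poor trifluoroethyl phosphonate with a crown-separated potassium ion eliminates from the kinetic adduct, so the ester ends up cis to the C5 chain (6Z in chain numbering).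

Step 4
Reactants: 7 Z-enoate
Product: 8 (2Z,6S)-6-(tert-butyldimethylsilyloxy)-2,6-dimethylocta-2,7-dien-1-ol
Conditions: i-Bu2AlH, CH2Cl2, −78 °C; aq. KNaC4H4O6 work-up
Reagents that add atoms: none
Why: Hydride 1,2-reduction of the unsaturated ester by i-Bu2AlH gives the allylic alcohol without touching the alkene geometry or the silyl ether.

Step 5
Reactants: 8 Z-allylic alcohol
Product: 10 (3S,6Z)-8-bromo-3-(tert-butyldimethylsilyloxy)-3,7-dimethylocta-1,6-diene, via allylic mesylate 9 (not isolated)
Conditions: MsCl, Et3N, THF, −40 °C; then LiBr, THF, 0 °C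
Reagents that add atoms: lithium bromide [Li+].[Br-]; methanesulfonyl chloride CS(=O)(=O)Cl (its atoms stay only in 9)
Why: Mesylation followed by SN2 displacement with bromide at the primary allylic carbon under cold, non-ionising conditions is the usual way to make neryl-type bromides without loss of the Z geometry.

Step 6
Reactants: 1 (S)-(+)-linalool
Product: 11 (3S)-3,7-dimethyl-3-(triethylsilyloxy)octa-1,6-diene
Conditions: TESOTf, 2,6-lutidine, CH2Cl2, −78 → 0 °C
Reagents that add atoms: triethylsilyl trifluoromethanesulfonate CC[Si](CC)(CC)OS(=O)(=O)C(F)(F)F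
Why: The same silyl ether formation as in step 1; triethylsilyl is chosen so that fluoride can later remove it while the tert-butyldimethylsilyl ether at C3 stays.

Step 7
Reactants: 11 linalool triethylsilyl ether
Product: 12 (3S)-3,7-dimethyl-3-(triethylsilyloxy)oct-6-en-2-one
Conditions: PdCl2(quinox) (cat.; quinox = 2-(4,5-dihydrooxazol-2-yl)quinoline), AgSbF6 (cat.), aq. t-BuOOH, CH2Cl2, 0 °C → rt
Reagents that add atoms: tert-butyl hydroperoxide CC(C)(C)OO
Why: Wacker-type oxidation in its hydroperoxide-mediated, ligand-controlled form converts protected allylic alcohols into methyl ketones, acts only on the monosubstituted alkene, and cannot epimerise the quaternary C11.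

Step 8
Reactants: 12 tail methyl ketone; 10 head Z-allylic bromide
Product: 14 (3S,6Z,11S)-3-(tert-butyldimethylsilyloxy)-3,7,11,15-tetramethyl-11-(triethylsilyloxy)hexadeca-1,6,14-trien-10-one, via lithium enolate 13 (not isolated)
Conditions: LiN(SiMe3)2, THF, −78 °C; then 10, DMPU, −78 → −30 °C
Reagents that add atoms: none
Why: Alkylation of a ketone lithium enolate (SN2) by the reactive primary allylic bromide forms C8–C9; the other α-carbon is quaternary, so only the methyl group can enolise, and the low temperature limits proton exchange and keeps the Z geometry.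

Step 9
Reactants: 14 C20 ketone
Product: 15 (3S,6Z,10S,11S)-3-(tert-butyldimethylsilyloxy)-3,7,11,15-tetramethyl-11-(triethylsilyloxy)hexadeca-1,6,14-trien-10-ol
Conditions: (R)-2-methyl-CBS-oxazaborolidine, catecholborane, toluene, −78 → −40 °C; then MeOH, aq. NaOH wash
Reagents that add atoms: none
Why: Corey–Bakshi–Shibata reduction: the (R)-oxazaborolidine binds the carbonyl lone pair on the side of the small CH2 arm and delivers hydride to the face that gives the (10S)-alcohol, the Felkin–Anh preference of the α-silyloxy ketone pointing the same way, while catecholborane leaves the alkenes alone at this temperature.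

Step 10
Reactants: 15 (10S)-alcohol
Product: 16 (3S,6Z,10S,11S)-3-(tert-butyldimethylsilyloxy)-3,7,11,15-tetramethyl-11-(triethylsilyloxy)hexadeca-1,6,14-trien-10-yl methanesulfonate
Conditions: MsCl, Et3N, DMAP (cat.), CH2Cl2, 0 °C
Reagents that add atoms: methanesulfonyl chloride CS(=O)(=O)Cl
Why: Sulfonate ester formation (mesylation through sulfene) turns the hindered secondary hydroxyl into a leaving group with retention at C10.

Step 11
Reactants: 16 C10 mesylate
Product: 18 (3S,6Z,10R,11S)-3-(tert-butyldimethylsilyloxy)-10,11-epoxy-3,7,11,15-tetramethylhexadeca-1,6,14-triene, via hydroxy mesylate 17 (not isolated)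
Conditions: Bu4NF, THF, 0 °C → rt
Reagents that add atoms: none
Why: Fluoride desilylation is much faster for the triethylsilyl than for the tertiary tert-butyldimethylsilyl ether, and the freed C11 alkoxide closes the oxirane by intramolecular Williamson displacement (3-exo-tet) with inversion at C10, giving the cis-epoxide with C9 and C12 on the same side.

Step 12
Reactants: 18 (6Z)-cis-10,11-epoxide
Product: 20 (1S,2S,3S,4R)-2-[(3S)-3-(tert-butyldimethylsilyloxy)-3-methylpent-4-enyl]-1,3-dimethyl-3-(4-methylpent-3-enyl)-7-oxabicyclo[2.2.1]heptane, via C7 cation 19 (not isolated)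
Conditions: BF3·OEt2, CH2Cl2, −78 °C; then Et3N, aq. NaHCO3
Reagents that add atoms: none
Why: BF3 activates the oxirane, the C6=C7 π bond attacks the tertiary carbon C11 anti to the breaking C11–O bond to give zwitterion 19 with a tertiary cation at C7, and the boron-bound oxygen on C10 then traps that cation; this is the cationic epoxy-olefin cyclization of terpenoid epoxides in its known variant where the oxirane oxygen, not proton loss, ends the reaction (the way 7-oxabicyclo[2.2.1]heptanes arise from 6,7-epoxygeranyl esters). The cyclohexane C6–C7–C8–C9–C10–C11 closes in a 6-endo mode in which both alkene carbons and both oxirane carbons become ring members, and the five-membered ether ring C7–O–C10 closes across the 1,4-positions once C10 flips the chair into a boat. C11 is inverted by the anti opening, so the cis-oxirane places C12 on the face of the C10 oxygen (exo) and the C11 methyl endo, while C10 keeps its configuration. C6 is set by a chair-like transition state in which the Z geometry forces the C5 chain axial and trans to C12, hence endo, and C7 is fixed because the C10 oxygen can reach the cation only from its own face. The step needs anti opening at the tertiary carbon, chair rather than boat closure, and oxygen capture faster than proton loss, hydride shift or attack by C14=C15; these rest on the tertiary/secondary bias of the oxirane, the Z-alkene, the cis-1,4 proximity of alkoxide and cation in a base-free medium at −78 °C, the bulky silyl ether on the C3 oxygen, and the fact that C14=C15 could reach C7 only through a bridging 1,3-diaxial closure.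

Step 13
Reactants: 20 oxabicycle
Product: 21 (1S,2S,3S,4R)-2-[(3S)-3-(tert-butyldimethylsilyloxy)-3-methylpent-4-enyl]-3-{2-[(2R)-3,3-dimethyloxiran-2-yl]ethyl}-1,3-dimethyl-7-oxabicyclo[2.2.1]heptane
Conditions: D-fructose-derived Shi ketone (cat.), KHSO5 (as 2KHSO5·KHSO4·K2SO4), K2CO3, Bu4NHSO4, MeCN/CH2(OMe)2, aq. Na2B4O7/Na2EDTA buffer, 0 °C
Reagents that add atoms: potassium peroxymonosulfate [K+].[O-]S(=O)(=O)OO
Why: Shi asymmetric epoxidation (chiral dioxirane, spiro transition state) acts only on the remaining trisubstituted alkene, the D-fructose-derived ketone giving the R configuration at C14 under reagent control, while the vinyl group is too electron-poor and hindered to react.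

Step 14
Reactants: 21 (14R)-14,15-epoxide
Product: 22 (3S)-3-bromo-5-{(1R,2S,3S,4S)-3-[(3S)-3-(tert-butyldimethylsilyloxy)-3-methylpent-4-enyl]-2,4-dimethyl-7-oxabicyclo[2.2.1]heptan-2-yl}-2-methylpentan-2-ol
Conditions: Li2NiBr4, THF, 0 °C → rt; pH 7 phosphate buffer
Reagents that add atoms: dilithium tetrabromonickelate [Li+].[Li+].[Br-].[Br-].[Br-].[Br-].[Ni+2]
Why: Nucleophilic epoxide opening by the soft bromide of Li2NiBr4 goes by SN2 at the less substituted C14 with inversion, which gives the (14S)-bromide with the tertiary C15 alcohol and avoids the acid-type opening at C15.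

Step 15
Reactants: 22 bromohydrin
Product: 25 (1S,2S,3S,4R)-3-[(3S)-3-bromo-4-chloro-4-methylpentyl]-2-[(3S)-3-(tert-butyldimethylsilyloxy)-3-methylpent-4-enyl]-1,3-dimethyl-7-oxabicyclo[2.2.1]heptane, via chlorosulfite 23 (not isolated), via bromonium chloride 24 (not isolated)
Conditions: SOCl2, pyridine, CH2Cl2, −40 → 0 °C
Reagents that add atoms: thionyl chloride ClS(Cl)=O
Why: Deoxychlorination with neighbouring-group participation: the tertiary chlorosulfite ionises with anchimeric help from the anti bromine to a bromonium ion that chloride opens at the tertiary C15, so the C14–Br bond and its configuration are kept.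

Step 16
Reactants: 25 silyl ether of the target
Product: 26 (3S)-5-[(1S,2S,3S,4R)-3-[(3S)-3-bromo-4-chloro-4-methylpentyl]-1,3-dimethyl-7-oxabicyclo[2.2.1]heptan-2-yl]-3-methylpent-1-en-3-ol
Conditions: HF·pyridine, pyridine, THF, 0 °C → rt
Reagents that add atoms: none
Why: Fluoride-mediated desilylation under buffered, weakly acidic conditions removes the tertiary silyl ether without the E2 loss of halide that a basic fluoride source could cause.

**Compound list**

1 | (S)-(+)-linalool, (3S)-3,7-dimethylocta-1,6-dien-3-ol | C=C[C@@](C)(O)CCC=C(C)C | starting material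
2 | (3S)-3-(tert-butyldimethylsilyloxy)-3,7-dimethylocta-1,6-diene | C=C[C@@](C)(O[Si](C)(C)C(C)(C)C)CCC=C(C)C | intermediate
3 | 3-[(3S)-3-(tert-butyldimethylsilyloxy)-3-methylpent-4-enyl]-5,5-dimethyl-1,2,4-trioxolane (ozonide, both epimers at the ring CH) | C=C[C@@](C)(O[Si](C)(C)C(C)(C)C)CCC1OOC(C)(C)O1 | intermediate
4 | (4S)-4-(tert-butyldimethylsilyloxy)-4-methylhex-5-enal | C=C[C@@](C)(O[Si](C)(C)C(C)(C)C)CCC=O | intermediate
5 | ethyl 2-[bis(2,2,2-trifluoroethoxy)phosphoryl]propanoate (racemic) | CCOC(=O)C(C)P(=O)(OCC(F)(F)F)OCC(F)(F)F | starting material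
6 | potassium salt of the α-carbanion of 5 | [K+].CCOC(=O)[C-](C)P(=O)(OCC(F)(F)F)OCC(F)(F)F | intermediate
7 | ethyl (2Z,6S)-6-(tert-butyldimethylsilyloxy)-2,6-dimethylocta-2,7-dienoate | C=C[C@@](C)(O[Si](C)(C)C(C)(C)C)CC/C=C(/C)C(=O)OCC | intermediate
8 | (2Z,6S)-6-(tert-butyldimethylsilyloxy)-2,6-dimethylocta-2,7-dien-1-ol | C=C[C@@](C)(O[Si](C)(C)C(C)(C)C)CC/C=C(/C)CO | intermediate
9 | (2Z,6S)-6-(tert-butyldimethylsilyloxy)-2,6-dimethylocta-2,7-dien-1-yl methanesulfonate | C=C[C@@](C)(O[Si](C)(C)C(C)(C)C)CC/C=C(/C)COS(C)(=O)=O | intermediate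
10 | (3S,6Z)-8-bromo-3-(tert-butyldimethylsilyloxy)-3,7-dimethylocta-1,6-diene | C=C[C@@](C)(O[Si](C)(C)C(C)(C)C)CC/C=C(/C)CBr | intermediate
11 | (3S)-3,7-dimethyl-3-(triethylsilyloxy)octa-1,6-diene | C=C[C@@](C)(O[Si](CC)(CC)CC)CCC=C(C)C | intermediate
12 | (3S)-3,7-dimethyl-3-(triethylsilyloxy)oct-6-en-2-one | CC(=O)[C@@](C)(O[Si](CC)(CC)CC)CCC=C(C)C | intermediate
13 | lithium (3S)-3,7-dimethyl-3-(triethylsilyloxy)octa-1,6-dien-2-olate (enolate of 12) | [Li+].C=C([O-])[C@@](C)(O[Si](CC)(CC)CC)CCC=C(C)C | intermediate
14 | (3S,6Z,11S)-3-(tert-butyldimethylsilyloxy)-3,7,11,15-tetramethyl-11-(triethylsilyloxy)hexadeca-1,6,14-trien-10-one | C=C[C@@](C)(O[Si](C)(C)C(C)(C)C)CC/C=C(/C)CCC(=O)[C@@](C)(O[Si](CC)(CC)CC)CCC=C(C)C | intermediate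
15 | (3S,6Z,10S,11S)-3-(tert-butyldimethylsilyloxy)-3,7,11,15-tetramethyl-11-(triethylsilyloxy)hexadeca-1,6,14-trien-10-ol | C=C[C@@](C)(O[Si](C)(C)C(C)(C)C)CC/C=C(/C)CC[C@H](O)[C@@](C)(O[Si](CC)(CC)CC)CCC=C(C)C | intermediate
16 | (3S,6Z,10S,11S)-3-(tert-butyldimethylsilyloxy)-3,7,11,15-tetramethyl-11-(triethylsilyloxy)hexadeca-1,6,14-trien-10-yl methanesulfonate | C=C[C@@](C)(O[Si](C)(C)C(C)(C)C)CC/C=C(/C)CC[C@H](OS(C)(=O)=O)[C@@](C)(O[Si](CC)(CC)CC)CCC=C(C)C | intermediate
17 | (3S,6Z,10S,11S)-3-(tert-butyldimethylsilyloxy)-11-hydroxy-3,7,11,15-tetramethylhexadeca-1,6,14-trien-10-yl methanesulfonate (present as its tetrabutylammonium alkoxide) | C=C[C@@](C)(O[Si](C)(C)C(C)(C)C)CC/C=C(/C)CC[C@H](OS(C)(=O)=O)[C@@](C)(O)CCC=C(C)C | intermediate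
18 | (3S,6Z,10R,11S)-3-(tert-butyldimethylsilyloxy)-10,11-epoxy-3,7,11,15-tetramethylhexadeca-1,6,14-triene | C=C[C@@](C)(O[Si](C)(C)C(C)(C)C)CC/C=C(/C)CC[C@H]1O[C@@]1(C)CCC=C(C)C | intermediate
19 | monocyclic zwitterion: cyclohexyl cation at C7 with the C10 oxygen bound to BF3 (C6, C10, C11 as in 20) | C=C[C@@](C)(O[Si](C)(C)C(C)(C)C)CC[C@H]1[C@](C)(CCC=C(C)C)[C@H](O[B-](F)(F)F)CC[C+]1C | intermediate
20 | (1S,2S,3S,4R)-2-[(3S)-3-(tert-butyldimethylsilyloxy)-3-methylpent-4-enyl]-1,3-dimethyl-3-(4-methylpent-3-enyl)-7-oxabicyclo[2.2.1]heptane | C=C[C@@](C)(O[Si](C)(C)C(C)(C)C)CC[C@H]1[C@](C)(CCC=C(C)C)[C@H]2CC[C@]1(C)O2 | intermediate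
21 | (1S,2S,3S,4R)-2-[(3S)-3-(tert-butyldimethylsilyloxy)-3-methylpent-4-enyl]-3-{2-[(2R)-3,3-dimethyloxiran-2-yl]ethyl}-1,3-dimethyl-7-oxabicyclo[2.2.1]heptane | C=C[C@@](C)(O[Si](C)(C)C(C)(C)C)CC[C@H]1[C@](C)(CC[C@H]3OC3(C)C)[C@H]2CC[C@]1(C)O2 | intermediate
22 | (3S)-3-bromo-5-{(1R,2S,3S,4S)-3-[(3S)-3-(tert-butyldimethylsilyloxy)-3-methylpent-4-enyl]-2,4-dimethyl-7-oxabicyclo[2.2.1]heptan-2-yl}-2-methylpentan-2-ol | C=C[C@@](C)(O[Si](C)(C)C(C)(C)C)CC[C@H]1[C@](C)(CC[C@H](Br)C(C)(C)O)[C@H]2CC[C@]1(C)O2 | intermediate
23 | chlorosulfite ester of the tertiary alcohol of 22 | C=C[C@@](C)(O[Si](C)(C)C(C)(C)C)CC[C@H]1[C@](C)(CC[C@H](Br)C(C)(C)OS(Cl)=O)[C@H]2CC[C@]1(C)O2 | intermediate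
24 | C14–C15 bromonium ion of 25, chloride salt | C=C[C@@](C)(O[Si](C)(C)C(C)(C)C)CC[C@H]1[C@](C)(CC[C@@H]3[Br+]C3(C)C)[C@H]2CC[C@]1(C)O2.[Cl-] | intermediate
25 | (1S,2S,3S,4R)-3-[(3S)-3-bromo-4-chloro-4-methylpentyl]-2-[(3S)-3-(tert-butyldimethylsilyloxy)-3-methylpent-4-enyl]-1,3-dimethyl-7-oxabicyclo[2.2.1]heptane | C=C[C@@](C)(O[Si](C)(C)C(C)(C)C)CC[C@H]1[C@](C)(CC[C@H](Br)C(C)(C)Cl)[C@H]2CC[C@]1(C)O2 | intermediate
26 | (3S)-5-[(1S,2S,3S,4R)-3-[(3S)-3-bromo-4-chloro-4-methylpentyl]-1,3-dimethyl-7-oxabicyclo[2.2.1]heptan-2-yl]-3-methylpent-1-en-3-ol (CNP0297543.1) | C=C[C@@](C)(O)CC[C@H]1[C@](C)(CC[C@H](Br)C(C)(C)Cl)[C@H]2CC[C@]1(C)O2 | target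

**Step count**

Total: 16 steps (a one-flask sequence counts as one step). Longest linear sequence: 14 steps (steps 1–5, then 8–16); the tail branch (steps 6–7) joins at step 8.

**Steps most likely to fail**

Step 12. After the C6–C11 bond has formed, the C7 cation may lose a proton to give ring or exocyclic alkenes faster than the boron-bound oxygen reaches it, or the activated oxirane may undergo a hydride shift to the C10 ketone before the alkene engages. The fallback separates the two bond formations and sets out from 18. Cyclization with ZrCl4 in CH2Cl2 at −78 °C, conditions under which terpenoid epoxides are known to end in proton loss, should give the monocyclic alcohol with an exocyclic C7 methylene F1 together with its C7=C8 ring-alkene isomer F2. The mixture would be treated with Hg(OCOCF3)2 in CH2Cl2 at −20 °C, where intramolecular alkoxymercuration by the cis-1,4 hydroxyl (the classical cineole-type closure) should outrun attack on the remote alkenes, to give the primary organomercury trifluoroacetate F3 and the C8 organomercury trifluoroacetate F4. Alkaline NaBH4 would then reduce both to the same ether, and the route is rejoined at 20. The C6 configuration still depends on the chair closure of the C–C bond-forming event.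

Step 15. The chlorosulfite or the bromonium ion may lose a proton (dehydration to an isopropenyl or allylic bromide) instead of being captured by chloride, and some opening of the bromonium ion at C14 would scramble the halogens. The fallback sets out from alkene 20 and bypasses epoxide and bromohydrin. Electrophilic bromochlorination with tetrabutylammonium dichlorobromate (Bu4N BrCl2) in CH2Cl2 at 0 °C should add bromine to C14 and chloride to the tertiary C15 in the Markovnikov sense, the vinyl group being much less nucleophilic. It would give 25 together with its (14R)-epimer F5, since C14 is no longer under reagent control; after chromatographic separation the route is rejoined at 25.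

Step 7. Oxypalladation of a vinyl group shielded by the adjacent quaternary silyloxy carbon may be slow or may turn toward the aldehyde, and prolonged exposure could cost the triethylsilyl group. The fallback sets out from 11 and reaches the same ketone without palladium. Exhaustive ozonolysis (O3, CH2Cl2, −78 °C; PPh3) should give (2S)-2-methyl-2-(triethylsilyloxy)hexanedial F6. One equivalent of Ph3P=C(CH3)2 at −78 °C should olefinate only the unhindered aldehyde and restore the prenyl terminus, giving (2S)-2,6-dimethyl-2-(triethylsilyloxy)hept-5-enal F7. Addition of CH3MgBr to the remaining neopentyl aldehyde should give (3S)-3,7-dimethyl-3-(triethylsilyloxy)oct-6-en-2-ol F8 as a mixture of C2 epimers, and Dess–Martin oxidation returns the route to 12.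

**Further compounds**

F1 | step 12 | monocyclic alcohol with exocyclic C7 methylene (C6, C10, C11 as in 20) | C=C[C@@](C)(O[Si](C)(C)C(C)(C)C)CC[C@H]1[C@](C)(CCC=C(C)C)[C@H](O)CCC1=C
F2 | step 12 | C7=C8 ring-alkene isomer of F1 | C=C[C@@](C)(O[Si](C)(C)C(C)(C)C)CC[C@H]1[C@](C)(CCC=C(C)C)[C@H](O)CC=C1C
F3 | step 12 | 20 carrying CH2HgOCOCF3 in place of the C7 methyl group | C=C[C@@](C)(O[Si](C)(C)C(C)(C)C)CC[C@H]1[C@](C)(CCC=C(C)C)[C@H]2CC[C@]1(C[Hg]OC(=O)C(F)(F)F)O2
F4 | step 12 | 20 carrying HgOCOCF3 at C8, anti to the oxygen bridge | C=C[C@@](C)(O[Si](C)(C)C(C)(C)C)CC[C@H]1[C@](C)(CCC=C(C)C)[C@H]2C[C@@H]([Hg]OC(=O)C(F)(F)F)[C@]1(C)O2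
F5 | step 15 | (14R)-epimer of 25 | C=C[C@@](C)(O[Si](C)(C)C(C)(C)C)CC[C@H]1[C@](C)(CC[C@@H](Br)C(C)(C)Cl)[C@H]2CC[C@]1(C)O2
F6 | step 7 | (2S)-2-methyl-2-(triethylsilyloxy)hexanedial | O=C[C@@](C)(O[Si](CC)(CC)CC)CCC=O
F7 | step 7 | (2S)-2,6-dimethyl-2-(triethylsilyloxy)hept-5-enal | O=C[C@@](C)(O[Si](CC)(CC)CC)CCC=C(C)C
F8 | step 7 | (3S)-3,7-dimethyl-3-(triethylsilyloxy)oct-6-en-2-ol (both C2 epimers) | CC(O)[C@@](C)(O[Si](CC)(CC)CC)CCC=C(C)C
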